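Per minute is the unit I reckon in: a second-order constant times the concentration it works against becomes a rate in that unit, and the flask reads as a chain of time constants. Starting material opens to open intermediate, partner turns into second intermediate, the two intermediates couple to target, and target goes on to over-reaction product, while capture agent takes open intermediate aside.

common to all: capture agent 5.00 mM; time 3.0 h
- west: starting material 0.10 M (fed, over 2.5 h); partner 0.105 M; temperature 100 °C; all else is in the flask from the start; the feed brings no volume worth counting
- east: starting material 0.10 M; partner 0.105 M (fed, over 2.5 h); temperature 100 °C; all else is in the flask from the start; the feed brings no volume worth counting
- north-west: starting material 0.10 M (fed, over 2.5 h); partner 0.105 M; the addition at 60 °C, then warmed to 100 °C; the feed brings no volume worth counting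
- south-west: starting material 0.10 M; partner 0.105 M; everything together at the start at 60 °C, warmed to 100 °C at 2.5 h
- north-east: starting material 0.10 M; partner 0.105 M (fed, over 15 min); temperature 100 °C; all else is in the flask from the start; the feed brings no volume worth counting

- which flask leads in amount of target, in percent of the starting material charged ("all alike" within 1.5 percentage points) (west / east / north-west / south-west / north-east / all alike)
- how much target is there at the end, in percent of the starting material charged: west
- how much target is there at the end, in percent of the starting material charged: east
- how much target is there at the end, in percent of the starting material charged: north-west
- how much target is there at the end, in percent of the starting material charged: south-west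
- how much target is there at the end, in percent of the starting material charged: north-east

    partner → second intermediate (k1 = 0.0360 min⁻¹, Ea1 = 106 kJ mol⁻¹)
    starting material → open intermediate (k2 = 0.00304 min⁻¹, Ea2 = 125 kJ mol⁻¹)
    target → over-reaction product (k3 = 0.00766 min⁻¹, Ea3 = 106 kJ mol⁻¹)
    open intermediate + second intermediate → target (k4 = 0.0734 M⁻¹ min⁻¹, Ea4 = 84.0 kJ mol⁻¹)
    open intermediate + capture agent → trapped intermediate (k5 = 0.525 M⁻¹ min⁻¹, Ea5 = 83.0 kJ mol⁻¹)
    (constants at 100 °C)

First I ask which constants must be known well, taking north-east, where the partner goes in early. The charge of starting material need not be: opening is first-order, so the percentage asked does not carry it while [second intermediate] stands near the partner's charge. The capture constant need not be, since capture agent can bind 5.00% of the charge, so an error there moves a share of that size. The partner's constant need not be: its lifetime of 27.8 min is shorter than the run and costs a start-up delay of that order. The opening constant must be: its time constant of 5.48 h is longer than the run, so opening is unfinished at the end, and an error in it passes into target.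

Coupling, taken as pseudo-first-order at 0.00771 min⁻¹, and loss of target, at 0.00766 min⁻¹, must be known together. So I carry the balance ratio 1.01: the coupling rate at full [second intermediate] over the loss rate of target. Multiplied by [open intermediate] and by [second intermediate] over the partner's charge, it gives the ceiling, the [target] at which formation equals loss. At 100 °C, below the ceiling target rises, and above it target falls.

The ratio lets me give coupling and loss one rate, and the chain then solves by hand. With rate times run of 0.547 for opening and 1.39 for the other two, I reckon for north-east open intermediate at 21.4% and target at 12.8%, before capture and start-up delay lower it. That lies below the ceiling of 21.5%, so the run ends on the rising side. West and east bring their feed on average 1.25 h late, longer than north-east's delay of 35.3 min, so I put north-east first. The two cold flasks are hot for 30.0 min, and I put them last.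

The forecast also has north-east first, at 10.5%, lower than my figure, with west 5.8%, east 8.7%, north-west 0.55% and south-west 0.6%, holding that “the flask that wins has all the starting material hot from time zero”.

The simulation gives north-east first at 10.8%, then east 8.98%, west 5.99%, south-west 0.508% and north-west 0.493%.

After 3.00 h, north-east holds open intermediate 21.3% and second intermediate 0.0877 M, so its ceiling is 17.9%, and its target of 10.8% stands below that. North-west read after 12.0 h holds open intermediate 19.7% and second intermediate 0.0473 M, a ceiling of 8.91%, and its target has crossed above that, at 11.4%.

The numbers were drawn at random within sensible limits; what happens was integrated by code.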